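A direct plan would join a 2-ethoxy-2H-chromene A1 (rings A and C, built on a MOM-protected phloroglucinol ether) to the ring B arylboronic acid A2 under nickel catalysis to give the racemic 2-aryl-2H-chromene A3. It would then hydroborate A3 to the racemic trans alcohol A4, oxidise this to the flavan-3-one A5, reduce it with dynamic kinetic resolution to the cis (2R,3R) alcohol A6, esterify with the MOM-protected ferulic acid A7 to the ester A8, and cleave five MOM ethers with acid.
Weak point 1, the setting of C2 and C3: the centres would be made racemic and trans, erased by oxidation, and set again by a dynamic kinetic hydrogenation that has no precedent on flavan-3-ones, which enolise and oxidise easily; three redox steps for two centres, with the whole plan resting on the last.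
Weak point 2, the run-up: the oxygen patterns of rings A and B and the guaiacyl unit of A7 would be built by lithiation, C–H borylation and oxidation from bare arenes, many steps that form no bond of the skeleton although such arenes can be bought.
Weak point 3, the last step: acid methanolysis of five MOM ethers on the electron-rich flavan-3-yl cinnamate A8 would put the ester and the C2–O1 bond at risk when the material is most valuable.

**Retrosynthetic overview**
The only stereocentres, C2 (aryl, O1) and C3 (O-acyl), are cis in ring C; at the flavylium (anthocyanidin) oxidation level they are the two ends of one C2=C3 bond of a flat aromatic ring.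
Key disconnection: O1–C2 and C3–C4. Ring C is formed last, as an aromatic 1-benzopyrylium ring, by acid-mediated condensation of an intact ring A salicylaldehyde with an intact ring B α-benzoyloxy ketone; rings A and B are bought with their oxygen pattern.
Hydride transfer to C4 then gives the achiral flav-2-ene, and one enantioselective syn-hydrogenation of C2=C3 sets both centres together as (2R,3R); nothing is set, erased and set again.
The feruloyl C=C is made in the last step from vanillin by Knoevenagel–Doebner condensation on a 3-O-malonate, after the benzyl ethers are gone, so the ferulate needs no protecting group and no deprotection follows the sensitive ester.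

Key step: step 5

Assumption: which antipode of the diphosphine leads to the (2R,3R) product in step 7 cannot be derived by analogy for this substrate class; a test run would settle the choice.

Step 1
Reactants: 1 2,4,6-trihydroxybenzaldehyde
Product: 2 2,4-bis(benzyloxy)-6-hydroxybenzaldehyde
Conditions: BnBr (2.05 equiv), K2CO3 (2.1 equiv), DMF, 0 °C to rt
Reagents that add atoms: benzyl bromide, BrCc1ccccc1
Why: Williamson etherification, in which the hydroxyl para to the formyl group and one ortho hydroxyl are alkylated while the last ortho hydroxyl, held in a hydrogen bond to the aldehyde, stays free to become O1.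

Step 2
Reactants: 3 methyl 3,5-dihydroxy-4-methoxybenzoate
Product: 4 methyl 3,5-bis(benzyloxy)-4-methoxybenzoate
Conditions: BnBr (2.3 equiv), K2CO3 (2.5 equiv), DMF, 60 °C
Reagents that add atoms: benzyl bromide, BrCc1ccccc1
Why: Williamson etherification of both phenols; benzyl ethers withstand the organolithium of step 3 and the acid of step 5 and leave by hydrogenolysis before the ferulate alkene exists.

Step 3
Reactants: 4 methyl 3,5-bis(benzyloxy)-4-methoxybenzoate
Product: 6 1-[3,5-bis(benzyloxy)-4-methoxyphenyl]-2-chloroethan-1-one, via lithium hemiketal alkoxide 5 (not isolated)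
Conditions: ICH2Cl (2.0 equiv), MeLi·LiBr (1.9 equiv, slow addition), THF, −78 °C; AcOH, −78 °C to rt
Reagents that add atoms: chloroiodomethane, ClCI
Why: Chloromethyllithium homologation of an ester, in which iodine–lithium exchange gives LiCH2Cl that adds once because the tetrahedral alkoxide 5 is stable at −78 °C and collapses to the chloromethyl ketone only on the acid quench.

Step 4
Reactants: 6 1-[3,5-bis(benzyloxy)-4-methoxyphenyl]-2-chloroethan-1-one
Product: 7 2-[3,5-bis(benzyloxy)-4-methoxyphenyl]-2-oxoethyl benzoate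
Conditions: PhCO2Na (1.5 equiv), NaI (0.1 equiv), DMF, rt to 40 °C
Reagents that add atoms: sodium benzoate, [Na+].[O-]C(=O)c1ccccc1
Why: SN2 displacement of the activated phenacyl chloride by benzoate under iodide catalysis, which puts the C3 oxygen in place already acylated with a group that can later chelate rhodium.

Step 5
Reactants: 2 2,4-bis(benzyloxy)-6-hydroxybenzaldehyde; 7 2-[3,5-bis(benzyloxy)-4-methoxyphenyl]-2-oxoethyl benzoate
Product: 9 3-(benzoyloxy)-5,7-bis(benzyloxy)-2-[3,5-bis(benzyloxy)-4-methoxyphenyl]chromenylium chloride, via α-benzoyloxy-2-hydroxychalcone 8 (not isolated)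
Conditions: dry HCl (gas, saturated) in EtOAc, Me3SiCl (5 equiv), 0 °C to rt, dark; Et2O, filtration under argon
Reagents that add atoms: hydrogen chloride, Cl
Why: Acid-catalysed crossed aldol condensation of the enol of 7 with the protonated aldehyde 2 forms the C3–C4 bond (chalcone 8), the phenolic hydroxyl then adds to the protonated ketone to form the O1–C2 bond, and loss of water gives the aromatic 1-benzopyrylium cation. The closest known reaction type is the classical acid-mediated flavylium (anthocyanidin) synthesis from 2-hydroxybenzaldehydes and α-acyloxy or α-alkoxy aryl methyl ketones. Ring C closes by 6-exo-trig attack of oxygen on the carbonyl carbon followed by dehydration, and aromatisation to the 10 π-electron cation drives it, so the closure fights neither strain nor entropy. No stereocentre is formed: C2 and C3 are deliberately left sp2 so that step 7 can set both in one syn addition. The selectivity needed is a single crossed condensation and survival of the benzoate: 7 has one enolisable carbon, 2 has none and only one free hydroxyl, and Me3SiCl removes the two equivalents of water so that the 3-O-benzoyl group is not hydrolysed while the salt precipitates.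

Step 6
Reactants: 9 3-(benzoyloxy)-5,7-bis(benzyloxy)-2-[3,5-bis(benzyloxy)-4-methoxyphenyl]chromenylium chloride
Product: 10 5,7-bis(benzyloxy)-2-[3,5-bis(benzyloxy)-4-methoxyphenyl]-4H-chromen-3-yl benzoate
Conditions: Hantzsch ester (diethyl 2,6-dimethyl-1,4-dihydropyridine-3,5-dicarboxylate, 1.05 equiv), CH2Cl2, 0 °C, argon, dark; aq NaHCO3 wash
Reagents that add atoms: none
Why: Hydride transfer from a 1,4-dihydropyridine to a pyrylium-type cation, which should take place at the unsubstituted C4 and not at the hindered C2 that carries the aryl group, to give the neutral achiral flav-2-ene while the pyridine formed takes up the acid.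

Step 7
Reactants: 10 5,7-bis(benzyloxy)-2-[3,5-bis(benzyloxy)-4-methoxyphenyl]-4H-chromen-3-yl benzoate
Product: 11 (2R,3R)-5,7-bis(benzyloxy)-2-[3,5-bis(benzyloxy)-4-methoxyphenyl]chroman-3-yl benzoate
Conditions: [Rh(cod)(Me-DuPhos)]BF4 (3 mol%, whichever enantiomer leads to the (2R,3R) product), H2 (50 bar), CH2Cl2, 40 °C
Reagents that add atoms: none
Why: Proposed new method: enantioselective hydrogenation of a tetrasubstituted 3-acyloxy-2-aryl-4H-chromene, in which the cationic monovalent rhodium diphosphine should bind the C2=C3 bond and the benzoate carbonyl as a five-membered chelate, add H2 to give a trivalent rhodium dihydride and deliver both hydrogens to one face, so that syn addition fixes the 2,3-cis relation and the ligand selects the face that gives (2R,3R); the closest known reaction types are the rhodium–diphosphine hydrogenation of enol esters and of tetrasubstituted enamides and the iridium-catalysed hydrogenation of 2-aryl-4H-chromenes to flavans, and the benzyl ethers are inert to the homogeneous catalyst.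

Step 8
Reactants: 11 (2R,3R)-5,7-bis(benzyloxy)-2-[3,5-bis(benzyloxy)-4-methoxyphenyl]chroman-3-yl benzoate
Product: 12 (2R,3R)-5,7-bis(benzyloxy)-2-[3,5-bis(benzyloxy)-4-methoxyphenyl]chroman-3-ol
Conditions: K2CO3 (0.5 equiv), MeOH/THF 1:1, rt to 40 °C
Reagents that add atoms: none
Why: Base-catalysed transesterification of the benzoate with methanol at the acyl carbon, which touches neither C2 nor C3; the 4'-methoxy group rules out base-induced ring opening through a ring B quinone methide.

Step 9
Reactants: 12 (2R,3R)-5,7-bis(benzyloxy)-2-[3,5-bis(benzyloxy)-4-methoxyphenyl]chroman-3-ol; 13 Meldrum's acid (2,2-dimethyl-1,3-dioxane-4,6-dione)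
Product: 14 3-{[(2R,3R)-5,7-bis(benzyloxy)-2-[3,5-bis(benzyloxy)-4-methoxyphenyl]chroman-3-yl]oxy}-3-oxopropanoic acid
Conditions: 13 (1.5 equiv), toluene, 95 °C
Reagents that add atoms: none
Why: Thermal acylation of an alcohol by Meldrum's acid (ring opening at the acyl carbon with loss of acetone) gives the malonic half-ester without base or coupling reagent, the axial 3-OH being the only nucleophile present.

Step 10
Reactants: 14 3-{[(2R,3R)-5,7-bis(benzyloxy)-2-[3,5-bis(benzyloxy)-4-methoxyphenyl]chroman-3-yl]oxy}-3-oxopropanoic acid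
Product: 15 3-{[(2R,3R)-2-(3,5-dihydroxy-4-methoxyphenyl)-5,7-dihydroxychroman-3-yl]oxy}-3-oxopropanoic acid
Conditions: H2 (1 atm), Pd(OH)2/C (20 wt%), THF/MeOH 1:1, rt; filtration under argon, used crude
Reagents that add atoms: none
Why: Hydrogenolysis of the four aryl benzyl ethers over palladium at a stage where no alkene is present; the ester, the free acid and the C2–O1 bond should survive at 1 atm and room temperature.

Step 11
Reactants: 15 3-{[(2R,3R)-2-(3,5-dihydroxy-4-methoxyphenyl)-5,7-dihydroxychroman-3-yl]oxy}-3-oxopropanoic acid; 16 vanillin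
Product: 18 4'-O-methylepigallocatechin-3-O-ferulate, via arylidenemalonic half-ester 17 (not isolated)
Conditions: 16 (1.3 equiv), β-alanine (0.2 equiv), pyridine, 50 °C, argon, dark; cold aq citric acid/EtOAc; Sephadex LH-20 (MeOH)
Reagents that add atoms: none
Why: Knoevenagel–Doebner condensation of a malonic half-ester with an unprotected hydroxybenzaldehyde, in which amine-catalysed condensation and decarboxylation in pyridine give the (E)-cinnamate directly; the 4'-methoxy group blocks base-induced epimerisation at C2, and no hydrogen, acid or fluoride is used once the alkene exists.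

**Compound list**
1 | 2,4,6-trihydroxybenzaldehyde | O=Cc1c(O)cc(O)cc1O | starting material
2 | 2,4-bis(benzyloxy)-6-hydroxybenzaldehyde | O=Cc1c(O)cc(OCc2ccccc2)cc1OCc1ccccc1 | intermediate
3 | methyl 3,5-dihydroxy-4-methoxybenzoate | COC(=O)c1cc(O)c(OC)c(O)c1 | starting material
4 | methyl 3,5-bis(benzyloxy)-4-methoxybenzoate | COC(=O)c1cc(OCc2ccccc2)c(OC)c(OCc2ccccc2)c1 | intermediate
5 | lithium 1-[3,5-bis(benzyloxy)-4-methoxyphenyl]-2-chloro-1-methoxyethan-1-olate | [Li+].[O-]C(CCl)(OC)c1cc(OCc2ccccc2)c(OC)c(OCc2ccccc2)c1 | intermediate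
6 | 1-[3,5-bis(benzyloxy)-4-methoxyphenyl]-2-chloroethan-1-one | ClCC(=O)c1cc(OCc2ccccc2)c(OC)c(OCc2ccccc2)c1 | intermediate
7 | 2-[3,5-bis(benzyloxy)-4-methoxyphenyl]-2-oxoethyl benzoate | O=C(OCC(=O)c1cc(OCc2ccccc2)c(OC)c(OCc2ccccc2)c1)c1ccccc1 | intermediate
8 | 3-[2,4-bis(benzyloxy)-6-hydroxyphenyl]-1-[3,5-bis(benzyloxy)-4-methoxyphenyl]-1-oxoprop-2-en-2-yl benzoate (alkene geometry equilibrates in the acid) | O=C(c1cc(OCc2ccccc2)c(OC)c(OCc2ccccc2)c1)C(OC(=O)c1ccccc1)=Cc1c(O)cc(OCc2ccccc2)cc1OCc1ccccc1 | intermediate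
9 | 3-(benzoyloxy)-5,7-bis(benzyloxy)-2-[3,5-bis(benzyloxy)-4-methoxyphenyl]chromenylium chloride | [Cl-].COc1c(OCc2ccccc2)cc(cc1OCc1ccccc1)-c1[o+]c2cc(OCc3ccccc3)cc(OCc3ccccc3)c2cc1OC(=O)c1ccccc1 | intermediate
10 | 5,7-bis(benzyloxy)-2-[3,5-bis(benzyloxy)-4-methoxyphenyl]-4H-chromen-3-yl benzoate | O=C(OC1=C(Oc2cc(OCc3ccccc3)cc(OCc3ccccc3)c2C1)c1cc(OCc2ccccc2)c(OC)c(OCc2ccccc2)c1)c1ccccc1 | intermediate
11 | (2R,3R)-5,7-bis(benzyloxy)-2-[3,5-bis(benzyloxy)-4-methoxyphenyl]chroman-3-yl benzoate | O=C(c1ccccc1)O[C@@H]2Cc3c(OCc4ccccc4)cc(OCc4ccccc4)cc3O[C@@H]2c2cc(OCc4ccccc4)c(OC)c(OCc4ccccc4)c2 | intermediate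
12 | (2R,3R)-5,7-bis(benzyloxy)-2-[3,5-bis(benzyloxy)-4-methoxyphenyl]chroman-3-ol | O[C@@H]1Cc2c(OCc3ccccc3)cc(OCc3ccccc3)cc2O[C@@H]1c1cc(OCc2ccccc2)c(OC)c(OCc2ccccc2)c1 | intermediate
13 | Meldrum's acid (2,2-dimethyl-1,3-dioxane-4,6-dione) | CC1(C)OC(=O)CC(=O)O1 | starting material
14 | 3-{[(2R,3R)-5,7-bis(benzyloxy)-2-[3,5-bis(benzyloxy)-4-methoxyphenyl]chroman-3-yl]oxy}-3-oxopropanoic acid | OC(=O)CC(=O)O[C@@H]1Cc2c(OCc3ccccc3)cc(OCc3ccccc3)cc2O[C@@H]1c1cc(OCc2ccccc2)c(OC)c(OCc2ccccc2)c1 | intermediate
15 | 3-{[(2R,3R)-2-(3,5-dihydroxy-4-methoxyphenyl)-5,7-dihydroxychroman-3-yl]oxy}-3-oxopropanoic acid | OC(=O)CC(=O)O[C@@H]1Cc2c(O)cc(O)cc2O[C@@H]1c1cc(O)c(OC)c(O)c1 | intermediate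
16 | vanillin (4-hydroxy-3-methoxybenzaldehyde) | COc1cc(C=O)ccc1O | starting material
17 | 2-{[(2R,3R)-2-(3,5-dihydroxy-4-methoxyphenyl)-5,7-dihydroxychroman-3-yl]oxycarbonyl}-3-(4-hydroxy-3-methoxyphenyl)prop-2-enoic acid (either alkene geometry) | COc1cc(C=C(C(=O)O)C(=O)O[C@@H]2Cc3c(O)cc(O)cc3O[C@@H]2c2cc(O)c(OC)c(O)c2)ccc1O | intermediate
18 | 4'-O-methylepigallocatechin-3-O-ferulate, (2R,3R)-2-(3,5-dihydroxy-4-methoxyphenyl)-5,7-dihydroxychroman-3-yl (E)-3-(4-hydroxy-3-methoxyphenyl)prop-2-enoate | COc1cc(/C=C/C(=O)O[C@@H]2Cc3c(O)cc(O)cc3O[C@@H]2c2cc(O)c(OC)c(O)c2)ccc1O | target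

**Step count and risks**
Total step count: 11. Longest linear sequence: 10 steps (steps 2 to 11).

Steps most likely to fail:

Step 7 (Proposed new method). The hindered tetrasubstituted alkene may turn over slowly, the catalyst may select the face poorly, or the double bond may migrate into C3=C4 before reduction so that cis control is lost. The fallback uses known chemistry and sets out from 10. Hydrogenation with the achiral complex [Ir(cod)(PCy3)(py)]PF6 (H2, CH2Cl2), which reduces tetrasubstituted alkenes by syn addition, should give the racemic cis benzoate F1. Methanolysis (K2CO3, MeOH/THF) would give the racemic cis alcohol F2. Acylation with (1S)-(−)-camphanic chloride (pyridine, DMAP, CH2Cl2) would give the (2R,3R) camphanate F3 and the (2S,3S) camphanate F4, to be separated by crystallisation or chromatography. Methanolysis of F3 returns to the route at 12, at the cost of half the material.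

Step 5. The 3-O-benzoyl group may be lost by acidolysis at the cationic ring, or the cyclodehydration may stop short. The fallback sets out from 2 and 7 and carries no acyl group through the ring closure. The condensation would be run in HCl-saturated EtOAc/MeOH, so that the ester is cleaved on purpose and the stable 3-hydroxyflavylium chloride F5 crystallises. F5 would then be O-benzoylated with benzoyl chloride and 2,6-di-tert-butylpyridine in CH2Cl2 to return to the route at 9.

Step 11. Ring A (C6, C8) may be aminoalkylated by the imine of vanillin, the malonate may decarboxylate to an acetate before it condenses, or the free polyphenol may oxidise. The fallback sets out from 12 and replaces the condensation by acylation of a silyl-protected core.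
- Hydrogenolysis (H2, Pd(OH)2/C) would give 4'-O-methylepigallocatechin F6.
- TBSCl and imidazole in DMF should silylate the four phenols and leave the hindered axial 3-OH, giving the tetrasilyl ether F7.
- Ferulic acid would be silylated twice (TBSCl, imidazole) to the silyl ester F8, whose silyl ester alone is hydrolysed with K2CO3 in aqueous methanol to 4-O-TBS-ferulic acid F9.
- Carbodiimide esterification of F7 with F9 (EDC·HCl, DMAP, CH2Cl2) would give the pentasilyl ester F10.
- Et3N·3HF in THF/MeCN would remove the five silyl groups and return to the route at 18.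

Further compounds
F1 | step 7 | racemic cis-5,7-bis(benzyloxy)-2-[3,5-bis(benzyloxy)-4-methoxyphenyl]chroman-3-yl benzoate (one enantiomer drawn) | O=C(c1ccccc1)O[C@@H]2Cc3c(OCc4ccccc4)cc(OCc4ccccc4)cc3O[C@@H]2c2cc(OCc4ccccc4)c(OC)c(OCc4ccccc4)c2
F2 | step 7 | racemic cis-5,7-bis(benzyloxy)-2-[3,5-bis(benzyloxy)-4-methoxyphenyl]chroman-3-ol (one enantiomer drawn) | O[C@@H]1Cc2c(OCc3ccccc3)cc(OCc3ccccc3)cc2O[C@@H]1c1cc(OCc2ccccc2)c(OC)c(OCc2ccccc2)c1
F3 | step 7 | (2R,3R)-5,7-bis(benzyloxy)-2-[3,5-bis(benzyloxy)-4-methoxyphenyl]chroman-3-yl (1S,4R)-camphanate | O=C(O[C@@H]1Cc2c(OCc3ccccc3)cc(OCc3ccccc3)cc2O[C@@H]1c1cc(OCc2ccccc2)c(OC)c(OCc2ccccc2)c1)[C@@]12CC[C@@](C)(C(=O)O1)C2(C)C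
F4 | step 7 | (2S,3S)-5,7-bis(benzyloxy)-2-[3,5-bis(benzyloxy)-4-methoxyphenyl]chroman-3-yl (1S,4R)-camphanate | O=C(O[C@H]1Cc2c(OCc3ccccc3)cc(OCc3ccccc3)cc2O[C@H]1c1cc(OCc2ccccc2)c(OC)c(OCc2ccccc2)c1)[C@@]12CC[C@@](C)(C(=O)O1)C2(C)C
F5 | step 5 | 5,7-bis(benzyloxy)-2-[3,5-bis(benzyloxy)-4-methoxyphenyl]-3-hydroxychromenylium chloride | [Cl-].COc1c(OCc2ccccc2)cc(cc1OCc1ccccc1)-c1[o+]c2cc(OCc3ccccc3)cc(OCc3ccccc3)c2cc1O
F6 | step 11 | 4'-O-methylepigallocatechin, (2R,3R)-2-(3,5-dihydroxy-4-methoxyphenyl)chroman-3,5,7-triol | O[C@@H]1Cc2c(O)cc(O)cc2O[C@@H]1c1cc(O)c(OC)c(O)c1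
F7 | step 11 | (2R,3R)-5,7-bis(tert-butyldimethylsilyloxy)-2-[3,5-bis(tert-butyldimethylsilyloxy)-4-methoxyphenyl]chroman-3-ol | O[C@@H]1Cc2c(O[Si](C)(C)C(C)(C)C)cc(O[Si](C)(C)C(C)(C)C)cc2O[C@@H]1c1cc(O[Si](C)(C)C(C)(C)C)c(OC)c(O[Si](C)(C)C(C)(C)C)c1
F8 | step 11 | tert-butyldimethylsilyl (E)-3-[4-(tert-butyldimethylsilyloxy)-3-methoxyphenyl]prop-2-enoate | COc1cc(/C=C/C(=O)O[Si](C)(C)C(C)(C)C)ccc1O[Si](C)(C)C(C)(C)C
F9 | step 11 | (E)-3-[4-(tert-butyldimethylsilyloxy)-3-methoxyphenyl]prop-2-enoic acid | COc1cc(/C=C/C(=O)O)ccc1O[Si](C)(C)C(C)(C)C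
F10 | step 11 | (2R,3R)-5,7-bis(tert-butyldimethylsilyloxy)-2-[3,5-bis(tert-butyldimethylsilyloxy)-4-methoxyphenyl]chroman-3-yl (E)-3-[4-(tert-butyldimethylsilyloxy)-3-methoxyphenyl]prop-2-enoate | COc1cc(/C=C/C(=O)O[C@@H]2Cc3c(O[Si](C)(C)C(C)(C)C)cc(O[Si](C)(C)C(C)(C)C)cc3O[C@@H]2c2cc(O[Si](C)(C)C(C)(C)C)c(OC)c(O[Si](C)(C)C(C)(C)C)c2)ccc1O[Si](C)(C)C(C)(C)C
A1 | direct plan | racemic 2-ethoxy-5,7-bis(methoxymethoxy)-2H-chromene | CCOC1C=Cc2c(OCOC)cc(OCOC)cc2O1
A2 | direct plan | [4-methoxy-3,5-bis(methoxymethoxy)phenyl]boronic acid | COCOc1cc(cc(OCOC)c1OC)B(O)O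
A3 | direct plan | racemic 2-[4-methoxy-3,5-bis(methoxymethoxy)phenyl]-5,7-bis(methoxymethoxy)-2H-chromene | COCOc1cc(OCOC)c2C=CC(Oc2c1)c1cc(OCOC)c(OC)c(OCOC)c1
A4 | direct plan | racemic 2,3-trans-2-[4-methoxy-3,5-bis(methoxymethoxy)phenyl]-5,7-bis(methoxymethoxy)chroman-3-ol (one enantiomer drawn) | O[C@H]1Cc2c(OCOC)cc(OCOC)cc2O[C@@H]1c1cc(OCOC)c(OC)c(OCOC)c1
A5 | direct plan | racemic 2-[4-methoxy-3,5-bis(methoxymethoxy)phenyl]-5,7-bis(methoxymethoxy)chroman-3-one | COCOc1cc(OCOC)c2CC(=O)C(Oc2c1)c1cc(OCOC)c(OC)c(OCOC)c1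
A6 | direct plan | (2R,3R)-2-[4-methoxy-3,5-bis(methoxymethoxy)phenyl]-5,7-bis(methoxymethoxy)chroman-3-ol | O[C@@H]1Cc2c(OCOC)cc(OCOC)cc2O[C@@H]1c1cc(OCOC)c(OC)c(OCOC)c1
A7 | direct plan | (E)-3-[3-methoxy-4-(methoxymethoxy)phenyl]prop-2-enoic acid | COCOc1ccc(/C=C/C(=O)O)cc1OC
A8 | direct plan | (2R,3R)-2-[4-methoxy-3,5-bis(methoxymethoxy)phenyl]-5,7-bis(methoxymethoxy)chroman-3-yl (E)-3-[3-methoxy-4-(methoxymethoxy)phenyl]prop-2-enoate | COCOc1ccc(/C=C/C(=O)O[C@@H]2Cc3c(OCOC)cc(OCOC)cc3O[C@@H]2c2cc(OCOC)c(OC)c(OCOC)c2)cc1OC
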